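The pitfall in these flasks is to read electrophile lost as electrophile captured by nucleophile: by 30.0 min the south run had lost 62.0% of its electrophile but held 17.0% of target.

| setting | south | north | birch | maple |
|---|---|---|---|---|
| electrophile | 0.11 M | 0.11 M | 0.11 M | 0.11 M |
| nucleophile | 0.080 M | 0.16 M | 0.0990 M | 0.200 M |
| remark | run made earlier | run made earlier |  |  |
| time |  |  | 40 min | 40 min |

| run | time / min | electrophile / % | target / % |
|---|---|---|---|
| south | 2.00 | 68.8 | 27.3 |
| south | 5.00 | 59.1 | 30.2 |
| south | 10.0 | 52.2 | 27.4 |
| south | 15.0 | 47.2 | 23.9 |
| south | 20.0 | 43.7 | 20.8 |
| south | 30.0 | 38.0 | 17.0 |
| north | 2.00 | 44.5 | 50.0 |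
| north | 5.00 | 27.3 | 59.6 |
| north | 10.0 | 17.7 | 60.0 |
| north | 15.0 | 12.7 | 58.0 |
| north | 20.0 | 10.9 | 56.5 |
| north | 30.0 | 6.7 | 54.4 |

(scatter of a reading: 0.5 percentage points)

* part of the electrophile that has reacted at the end, birch
* part of the electrophile that has reacted at the end, maple
* what raising the concentration of nucleophile from its lowest to its highest value here does to the part of the electrophile that has reacted (changes below 5 percentage points count as none) (it falls / it rises / no change)



I read the falling target as a follow-up step in which target consumes one more electrophile. Captured electrophile is then the sum of electrophile lost and target present, divided by 2. That gave 39.5% in the south run at its last reading, and 35.5% already stood at 5.00 min, so capture was the fast rung of the ladder.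

From the last reading of each run I took the capture share, the electrophile captured per nucleophile charged, in moles. It read 0.543 in the south run and 0.508 in the north run, mean 0.525. Multiplying by c(nucleophile)/c(electrophile) gives an expected capture of 47.3% for birch and 95.5% for maple. I therefore expected nucleophile to be the limiting reagent in birch.

The slow rung came from the south run between 10.0 min and 30.0 min, where the follow-up step read 0.558 L mol⁻¹ min⁻¹. After capture in birch, that gives a half-life of 21.4 min, shorter than 40 min, so this rung counts. Second-order decay of the remainder gave me 77.0% reacted in birch. Exponential decay of maple's small remainder against its target gave 99.6%.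

The forecast, reasoning that “only about half the nucleophile is used”, gave 77% for birch, level with mine, and 97.5% for maple, below mine; for the reacted part its answer was: it rises.

The flasks gave 76.2% for birch and 99.6% for maple; for the reacted part the answer was: it rises, by 23 percentage points.

    nucleophile + acid set free ⇌ protonated nucleophile, settled at all times (K = 18000 L mol⁻¹)
    electrophile + target → side product (k = 0.600 L mol⁻¹ min⁻¹)
    electrophile + nucleophile → acid set free + target (k = 4.70 L mol⁻¹ min⁻¹)

Each side product counts as two, one of them captured, so birch at 40.0 min had captured 48.1% against my expected 47.3%, with 0.360% of its nucleophile still free. The neighbour of birch charged with 0.040 M of nucleophile has an expected capture of 19.1% by the same share. Its target and side product at 40.0 min come to 21.2% captured, with 0.341% of its nucleophile free and 61.9% of its electrophile unreacted.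

All runs come from a simulation on assumed constants; noise was put on by code.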